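**Strategy.** The route rests on excising C4 from the seven-membered ring (C1 carbinol, C2, C3 methyl carbon, C4, C5 ketone, quaternary C6, fusion carbon C10). What remains is a trans-fused hydrindanone whose C5 ketone, flanked by quaternary C6, can enolise only toward C3. The key-step precursor is therefore the single C3=C5 trimethylsilyl enol ether carrying all four stereocentres (C1 O-TBS, C9 O-TMS). Dichlorocarbene then delivers C4 in one operation: it bonds to C3 and C5, and the resulting siloxycyclopropane opens across C3–C5 to the ring-enlarged 4-chloro enone. Dechlorination, desilylation and vanilloylation of the C1 hydroxyl complete the target.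

Key step: step 12

Remarks on the chemistry:
- Atom labels of the target are kept for every intermediate (five-membered ring C6–C7–C8–C9–C10, C9 being the isopropyl carbinol); descriptors such as 6S refer to these labels, not to systematic locants.
- The chiral triazolium salt of step 2 is assumed to be used as the enantiomer that gives 6S; should the sense of induction be the opposite, the antipodal salt is taken.
- Compound 12 is expected as a mixture of C3 epimers, which is without consequence because C3 becomes sp2 in step 11.

**Route**

Step 1
Reactants: 1 2-methylcyclohexane-1,3-dione; 2 acrolein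
Product: 3 3-(1-methyl-2,6-dioxocyclohexyl)propanal
Conditions: H2O, rt
Reagents that add atoms: none
Why: Michael addition of the acidic cyclic 1,3-diketone to acrolein proceeds in water without added base and gives the achiral aldehyde whose quaternary carbon becomes C6.

Step 2
Reactants: 3 3-(1-methyl-2,6-dioxocyclohexyl)propanal
Product: 4 cis-fused ketol (6S,10R)-10-hydroxy-6-methylhydrindane-5,9-dione
Conditions: aminoindanol-derived N-pentafluorophenyl triazolium tetrafluoroborate (10 mol%), Et3N (10 mol%), CH2Cl2, rt
Reagents that add atoms: none
Why: In this desymmetrising intramolecular crossed aldehyde–ketone benzoin reaction the Breslow intermediate of the chiral triazolylidene attacks one of the two enantiotopic ring ketones, closing the five-membered ring through C9–C10 and fixing C6 as S, while the C10 carbinol set by the cis fusion is erased in step 3.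

Step 3
Reactants: 4 cis-fused ketol
Product: 5 enedione (6S)-6-methylhydrind-1(10)-ene-5,9-dione
Conditions: SOCl2, pyridine, CH2Cl2, 0 °C → rt
Reagents that add atoms: none
Why: Dehydration of the tertiary α-ketol through its chlorosulfite by pyridine-mediated E2 elimination can run only toward C1, because C6 is quaternary and C9 is a carbonyl, and gives the C9-conjugated C1=C10 alkene.

Step 4
Reactants: 5 enedione
Product: 6 C5 ethylene ketal of the enedione
Conditions: (TMSOCH2)2, TMSOTf (cat.), CH2Cl2, −78 → −20 °C
Reagents that add atoms: 1,2-bis(trimethylsilyloxy)ethane, C[Si](C)(C)OCCO[Si](C)(C)C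
Why: Silyl-triflate-catalysed dioxolanation (Noyori acetalisation) selects the saturated C5 ketone over the less electrophilic conjugated C9 ketone without moving the double bond, so that C9 is the only carbonyl left for the organometallic of step 5.

Step 5
Reactants: 6 C5 ethylene ketal of the enedione
Product: 7 tertiary allylic alcohol (6S,9R), C9 hydroxyl cis to the C6 methyl
Conditions: i-PrMgCl, CeCl3, THF, −78 → 0 °C
Reagents that add atoms: isopropylmagnesium chloride, CC(C)[Mg]Cl
Why: Organocerium 1,2-addition to the enone carbonyl suppresses enolisation, reduction and conjugate addition, and the isopropyl group should approach C9 on the face opposite the C6 methyl, which stands perpendicular to the nearly flat five-membered ring, so the new hydroxyl ends up cis to that methyl (9R).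

Step 6
Reactants: 7 tertiary allylic alcohol
Product: 8 epoxy alcohol (1R,6S,9R,10S), epoxide on the face of the C9 hydroxyl
Conditions: VO(acac)2 (cat.), t-BuOOH, CH2Cl2, 0 °C → rt
Reagents that add atoms: tert-butyl hydroperoxide, CC(C)(C)OO
Why: Vanadium-catalysed hydroxyl-directed epoxidation delivers oxygen from the vanadium alkoxide of the C9 hydroxyl to the syn face of C1=C10, which sets the C1–O configuration (1R).

Step 7
Reactants: 8 epoxy alcohol
Product: 9 trans-fused ketal diol (1R,6S,9R,10S)
Conditions: Cp2TiCl2, Mn, H2O, THF, rt
Reagents that add atoms: none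
Why: Radical reductive epoxide opening with Cp2TiCl (trivalent titanium, the Nugent–RajanBabu reagent) cleaves the tertiary C10–O bond, and the planar C10 radical should take a hydrogen atom from the titanium aqua complex on the face away from the C6 methyl, the C9 hydroxyl and the bulky C1 titanoxy group, giving the trans ring fusion (10S) and the secondary C1 alcohol.

Step 8
Reactants: 9 trans-fused ketal diol
Product: 10 dihydroxy ketone (1R,6S,9R,10S)-1,9-dihydroxy-9-isopropyl-6-methyl-trans-hydrindan-5-one
Conditions: 1 M HCl, THF, rt
Reagents that add atoms: water, O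
Why: Acid-catalysed acetal hydrolysis frees the C5 ketone, and since neither hydroxyl is allylic or β to the carbonyl no elimination or retro-aldol pathway is open.

Step 9
Reactants: 10 dihydroxy ketone
Product: 11 C1 O-TBS hydroxy ketone
Conditions: TBSOTf, 2,6-lutidine, CH2Cl2, −78 °C
Reagents that add atoms: tert-butyldimethylsilyl triflate, CC(C)(C)[Si](C)(C)OS(=O)(=O)C(F)(F)F
Why: Silylation with the reactive silyl triflate is needed for the axial C1 hydroxyl (syn to the C6 methyl) and at low temperature leaves the far more hindered tertiary C9 hydroxyl untouched.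

Step 10
Reactants: 11 C1 O-TBS hydroxy ketone
Product: 12 C3-methyl ketone (C3 epimers)
Conditions: LiN(i-Pr)2 (2.2 equiv), THF, −78 °C; MeI, −78 → −20 °C
Reagents that add atoms: iodomethane, CI
Why: In this enolate alkylation the first equivalent of amide takes the C9 hydroxyl proton and the second can form only the C3 enolate because C6 is quaternary, so methyl iodide installs the C3 methyl group.

Step 11
Reactants: 12 C3-methyl ketone
Product: 13 key-step precursor, C3=C5 trimethylsilyl enol ether with C1 O-TBS and C9 O-TMS (1R,6S,9R,10S)
Conditions: TMSOTf, Et3N, CH2Cl2, 0 °C → rt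
Reagents that add atoms: trimethylsilyl triflate, C[Si](C)(C)OS(=O)(=O)C(F)(F)F
Why: Soft enolisation with silyl triflate and amine gives the only possible enol ether (tetrasubstituted C3=C5) and silylates the tertiary C9 hydroxyl in the same operation, so no free hydroxyl is left to intercept the carbene.

Step 12
Reactants: 13 key-step precursor; 14 chloroform
Product: 16 4-chloro hydroazulenone (1R,6S,9R,10S) with C1 O-TBS and C9 O-TMS, via siloxy dichlorocyclopropane 15 (not isolated)
Conditions: KOt-Bu, hexane, −20 °C → rt; then PhMe, 110 °C
Reagents that add atoms: none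
Why: Dichlorocarbene, formed from chloroform by α-elimination, adds in a concerted [2+1] cheletropic step to the electron-rich C3=C5 enol ether on the face away from the C6 methyl, making C3–C4 and C4–C5; on warming, the C4 chloride lying over the six-membered ring ionises as the shared C3–C5 bond opens in a disrotatory two-electron electrocyclic process to a 2-siloxyallyl cation stabilised by the C3 methyl and the C5 oxygen, and chloride removes the silyl group to leave the C3=C4–C5=O unit. The closest known reaction type is dihalocarbene addition to cyclic trimethylsilyl enol ethers with cyclopropyl-to-allyl opening to ring-enlarged 2-halo enones. The cyclopropane closes by the [2+1] addition, and the seven-membered ring is not closed by a cyclisation but arises when the bond common to the three- and six-membered rings is cleaved. No stereocentre is created, since C3 and C5 of the cyclopropane return to sp2 and C1, C6, C9 and C10 are neither enolisable nor ionisable under these conditions. The one selectivity needed is the site of insertion, and it is secured by quaternary C6, which allows the C5 ketone a single enol ether (toward C3), this enol ether also being the only alkene in the substrate.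

Step 13
Reactants: 16 4-chloro hydroazulenone
Product: 17 hydroazulenone with C3=C4–C5=O, C1 O-TBS and C9 O-TMS
Conditions: Pd(OAc)2 (cat.), XPhos (cat.), HCO2Na, DMF, 80 °C
Reagents that add atoms: none
Why: In this palladium-catalysed formate hydrodehalogenation zerovalent palladium inserts into the carbonyl-activated vinylic C4–Cl bond, formate replaces chloride and loses CO2 to give a palladium hydride, and reductive elimination places hydrogen on C4 without reducing the enone.

Step 14
Reactants: 17 hydroazulenone bis-silyl ether
Product: 18 diol enone (1R,6S,9R,10S)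
Conditions: HF·pyridine, pyridine, THF, 0 °C → rt
Reagents that add atoms: none
Why: Fluoride desilylation under buffered, non-basic conditions removes the C1 TBS and C9 TMS groups and avoids the base that could start vinylogous elimination of the C1 oxygen through the C2 dienolate.

Step 15
Reactants: 19 vanillic acid
Product: 20 tert-butyldimethylsilyl 4-(tert-butyldimethylsilyloxy)-3-methoxybenzoate
Conditions: TBSCl (2.5 equiv), imidazole, DMF, rt
Reagents that add atoms: tert-butyldimethylsilyl chloride, CC(C)(C)[Si](C)(C)Cl
Why: Imidazole-promoted silylation caps both the phenol and the carboxylic acid, the silyl ester serving as the activated form for step 16.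

Step 16
Reactants: 20 bis-silylated vanillic acid
Product: 21 4-(tert-butyldimethylsilyloxy)-3-methoxybenzoyl chloride
Conditions: (COCl)2, DMF (cat.), CH2Cl2, 0 °C → rt
Reagents that add atoms: oxalyl chloride, O=C(Cl)C(Cl)=O
Why: The Vilsmeier chloride formed from oxalyl chloride and DMF converts the silyl ester directly into the acid chloride under neutral conditions that the aryl silyl ether survives.

Step 17
Reactants: 18 diol enone; 21 4-(tert-butyldimethylsilyloxy)-3-methoxybenzoyl chloride
Product: 22 C1 ester with O-TBS-protected phenol
Conditions: Et3N, DMAP, CH2Cl2, 0 °C → rt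
Reagents that add atoms: none
Why: DMAP-catalysed acylation through the acylpyridinium ion esterifies the secondary C1 hydroxyl with retention, while the tertiary C9 hydroxyl next to the isopropyl group is too hindered to react and the weak amine base does not enolise the enone.

Step 18
Reactants: 22 C1 ester with O-TBS-protected phenol
Product: 23 target, CNP0136950.1
Conditions: n-Bu4NF, AcOH, THF, 0 °C
Reagents that add atoms: none
Why: Fluoride cleavage of the aryl silyl ether is fast, and the acetic acid buffer keeps the medium from becoming basic enough to eliminate or transesterify the C1 ester.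

**Compound list**

1 | 2-methylcyclohexane-1,3-dione | CC1C(=O)CCCC1=O | starting material
2 | acrolein | C=CC=O | starting material
3 | 3-(1-methyl-2,6-dioxocyclohexyl)propanal | CC1(CCC=O)C(=O)CCCC1=O | intermediate
4 | cis-fused ketol: hydrindane with C5 and C9 ketones, C6 methyl and C10 hydroxyl cis to it (6S,10R) | O=C1CC[C@]2(C)C(=O)CCC[C@]12O | intermediate
5 | enedione: C9 ketone conjugated with C1=C10, C5 ketone, C6 methyl (6S) | O=C1CC[C@@]2(C)C1=CCCC2=O | intermediate
6 | C5 1,3-dioxolane of 5 (6S) | O=C1CC[C@@]2(C)C1=CCCC23OCCO3 | intermediate
7 | tertiary allylic alcohol: C9 hydroxyl and isopropyl, C1=C10, C5 dioxolane (6S,9R) | CC(C)[C@]1(O)CC[C@@]2(C)C1=CCCC23OCCO3 | intermediate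
8 | 1,10-epoxy alcohol, epoxide oxygen on the face of the C9 hydroxyl and C6 methyl (1R,6S,9R,10S) | O1[C@@H]2CCC3(OCCO3)[C@@]4(C)CC[C@@](O)(C(C)C)[C@@]124 | intermediate
9 | trans-fused ketal diol: C1 hydroxyl, C9 hydroxyl and C6 methyl on one face, C10 hydrogen on the other (1R,6S,9R,10S) | O[C@@H]1CCC2(OCCO2)[C@@]3(C)CC[C@@](O)(C(C)C)[C@H]13 | intermediate
10 | (1R,6S,9R,10S)-1,9-dihydroxy-9-isopropyl-6-methyl-trans-hydrindan-5-one | O[C@@H]1CCC(=O)[C@@]2(C)CC[C@@](O)(C(C)C)[C@H]12 | intermediate
11 | C1 O-TBS ether of 10 | CC(C)(C)[Si](C)(C)O[C@@H]1CCC(=O)[C@@]2(C)CC[C@@](O)(C(C)C)[C@H]12 | intermediate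
12 | C3-methyl derivative of 11 (C3 epimers) | CC(C)(C)[Si](C)(C)O[C@@H]1CC(C)C(=O)[C@@]2(C)CC[C@@](O)(C(C)C)[C@H]12 | intermediate
13 | trans-hydrindane C3=C5 trimethylsilyl enol ether, C1 O-TBS, C9 O-TMS (1R,6S,9R,10S) | CC(C)(C)[Si](C)(C)O[C@@H]1CC(C)=C(O[Si](C)(C)C)[C@@]2(C)CC[C@@](O[Si](C)(C)C)(C(C)C)[C@H]12 | intermediate
14 | chloroform | ClC(Cl)Cl | starting material
15 | siloxy dichlorocyclopropane: CCl2 (C4) bridging C3 and C5 on the face opposite the C6 methyl | CC(C)(C)[Si](C)(C)O[C@@H]1C[C@@]2(C)C(Cl)(Cl)[C@@]2(O[Si](C)(C)C)[C@@]3(C)CC[C@@](O[Si](C)(C)C)(C(C)C)[C@H]13 | intermediate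
16 | 4-chloro hydroazulenone: C3(CH3)=C4(Cl)–C5=O, C1 O-TBS, C9 O-TMS (1R,6S,9R,10S) | CC(C)(C)[Si](C)(C)O[C@@H]1CC(C)=C(Cl)C(=O)[C@@]2(C)CC[C@@](O[Si](C)(C)C)(C(C)C)[C@H]12 | intermediate
17 | hydroazulenone: C3(CH3)=C4H–C5=O, C1 O-TBS, C9 O-TMS | CC(C)(C)[Si](C)(C)O[C@@H]1CC(C)=CC(=O)[C@@]2(C)CC[C@@](O[Si](C)(C)C)(C(C)C)[C@H]12 | intermediate
18 | diol enone (1R,6S,9R,10S)-1,9-dihydroxy-9-isopropyl-3,6-dimethyl hydroazulen-5-one with C3=C4 | O[C@@H]1CC(C)=CC(=O)[C@@]2(C)CC[C@@](O)(C(C)C)[C@H]12 | intermediate
19 | vanillic acid | COc1cc(C(=O)O)ccc1O | starting material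
20 | tert-butyldimethylsilyl 4-(tert-butyldimethylsilyloxy)-3-methoxybenzoate | COc1cc(C(=O)O[Si](C)(C)C(C)(C)C)ccc1O[Si](C)(C)C(C)(C)C | intermediate
21 | 4-(tert-butyldimethylsilyloxy)-3-methoxybenzoyl chloride | COc1cc(C(Cl)=O)ccc1O[Si](C)(C)C(C)(C)C | intermediate
22 | C1 4-(tert-butyldimethylsilyloxy)-3-methoxybenzoate of 18 | COc1cc(C(=O)O[C@@H]2CC(C)=CC(=O)[C@@]3(C)CC[C@@](O)(C(C)C)[C@H]23)ccc1O[Si](C)(C)C(C)(C)C | intermediate
23 | C1 4-hydroxy-3-methoxybenzoate (vanillate) of 18, (1R,6S,9R,10S) | COc1cc(C(=O)O[C@@H]2CC(C)=CC(=O)[C@@]3(C)CC[C@@](O)(C(C)C)[C@H]23)ccc1O | target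

**Step count.** Total: 18 steps. Longest linear sequence: 16 steps (steps 1–14, 17 and 18); steps 15 and 16 prepare the acyl chloride.

**Steps most likely to fail**

Step 12. Cleavage of the silyl enol ether by tert-butoxide back to the ketone may outrun carbene capture at the hindered tetrasubstituted alkene, or the halo enone may degrade under the basic conditions before the ring opening is complete. The fallback sets out from 13: cyclopropanation with the zinc carbenoid from Et2Zn and CH2I2 (Simmons–Smith reaction) should give the siloxycyclopropane F1. FeCl3 in DMF then oxidises it to an oxygen-centred radical that cleaves the C3–C5 bond and, after chlorine transfer to the tertiary C3 radical, gives the ring-enlarged β-chloro ketone F2. NaOAc in MeOH eliminates HCl toward C4, and the route is rejoined at 17, so that step 13 is not needed; any loss of the C9 silyl group on the way is harmless because step 14 removes it in any case.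

Step 7. Hydrogen-atom transfer to the planar C10 radical may occur from the wrong face and give the cis ring fusion, or the titanium reagent may deoxygenate the epoxide back to the alkene. The fallback sets out from 7: hydroboration–oxidation (BH3·THF; then NaOH, H2O2) is expected to add hydrogen to C10 and boron to C1 in a concerted syn fashion on the face away from the C6 methyl and the C9 oxygen, giving the trans-fused C1-epimeric diol F3. Dess–Martin periodinane oxidises the secondary alcohol to the C1 ketone F4 under neutral conditions that do not epimerise C10. LiBH(s-Bu)3 at −78 °C should then attack C1 from the equatorial side, the axial path being blocked by the syn-axial C6 methyl, and give the axial alcohol, which is 9.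

Step 13. Oxidative addition into the tetrasubstituted C4–Cl bond next to quaternary C6 may be too slow, so that decomposition or reduction of the enone competes. The fallback sets out from 13: the ring enlargement is run with bromoform and KOt-Bu, which should give, by way of the dibromocyclopropane F5 that opens on warming, the 4-bromo enone F6. Its weaker C–Br bond is reduced with Bu3SnH and catalytic Pd(PPh3)4 (zerovalent palladium) in toluene, and the route is rejoined at 17.

**Further compounds**

F1 | step 12 | siloxycyclopropane: CH2 (C4) bridging C3 and C5, C1 O-TBS, C5 O-TMS, C9 O-TMS | CC(C)(C)[Si](C)(C)O[C@@H]1C[C@@]2(C)C[C@@]2(O[Si](C)(C)C)[C@@]3(C)CC[C@@](O[Si](C)(C)C)(C(C)C)[C@H]13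
F2 | step 12 | β-chloro ketone: 3-chloro-3-methyl hydroazulen-5-one (C3 epimers), C1 O-TBS, C9 O-TMS | CC(C)(C)[Si](C)(C)O[C@@H]1CC(C)(Cl)CC(=O)[C@@]2(C)CC[C@@](O[Si](C)(C)C)(C(C)C)[C@H]12
F3 | step 7 | C1-epimeric ketal diol, trans-fused, C1 hydroxyl on the face of C10–H (1S,6S,9R,10S) | O[C@H]1CCC2(OCCO2)[C@@]3(C)CC[C@@](O)(C(C)C)[C@H]13
F4 | step 7 | C1 ketone of the trans-fused ketal, C9 hydroxyl retained | O=C1CCC2(OCCO2)[C@@]3(C)CC[C@@](O)(C(C)C)[C@H]13
F5 | step 13 | dibromocyclopropane: CBr2 (C4) bridging C3 and C5, C1 O-TBS, C5 O-TMS, C9 O-TMS | CC(C)(C)[Si](C)(C)O[C@@H]1C[C@@]2(C)C(Br)(Br)[C@@]2(O[Si](C)(C)C)[C@@]3(C)CC[C@@](O[Si](C)(C)C)(C(C)C)[C@H]13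
F6 | step 13 | 4-bromo enone: C3(CH3)=C4(Br)–C5=O, C1 O-TBS, C9 O-TMS | CC(C)(C)[Si](C)(C)O[C@@H]1CC(C)=C(Br)C(=O)[C@@]2(C)CC[C@@](O[Si](C)(C)C)(C(C)C)[C@H]12
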